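Dusk, charged at 0.0041 M, is the neighbour of amber at 0.0040 M, and I read amber from dusk by working with the fraction left, not the fraction made.

| flask | X | remark | time |
|---|---|---|---|
| dusk | 0.0041 M | run made earlier |  |
| spring | 0.0065 M | run made earlier |  |
| summer | 0.011 M | run made earlier |  |
| amber | 0.0040 M |  | 15 h |
| grey | 0.0060 M |  | 15 h |
| violet | 0.0080 M |  | 15 h |
| green | 0.012 M |  | 15 h |

| run | time / h | Z / % |
|---|---|---|
| dusk | 1.50 | 1.6 |
| dusk | 3.00 | 6.8 |
| dusk | 5.00 | 14.4 |
| dusk | 6.00 | 16.7 |
| dusk | 8.00 | 23.2 |
| spring | 1.50 | 4.6 |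
| spring | 3.00 | 6.6 |
| spring | 5.00 | 13.7 |
| spring | 6.00 | 16.6 |
| spring | 8.00 | 21.6 |
| summer | 0.667 | 0.3 |
| summer | 2.00 | 5.6 |
| summer | 4.00 | 9.9 |
| summer | 5.00 | 13.1 |
| summer | 8.00 | 18.1 |

(readings scatter by 1 percentage point)

- the numbers in the tables scatter by 1 percentage point (one standard deviation)
- "hardly changes" means that all values lie within two and a half points (for a concentration: within two and a half percent of the largest)

- [Z] at the end for amber, grey, violet, green, in this order
- how the row runs (rises, then falls / falls all the way / hardly changes / rises all the way / falls, then rises)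

The quantity I carry is the halving time of the charge not yet Z, the apparent first-order half-life, read from F, the fraction not yet Z, at time t:

halving time = t · ln 2 / (−ln F)

F at a later time = 0.5^(time / halving time)

Dusk's last reading leaves 76.8 % after 8.00 h, and that reads as 21.0 h. Because the charges of dusk and amber differ by 1.00 × 10⁻⁴ M, I give amber dusk's halving time and let it run to 15 h:

amber: F = 61.0 %, Z = 0.00156 M

My reckoning thus puts amber at 39.0 % made, less than the 43.5 % of a straight proportion in time. Green has summer as its neighbour, whose reading gives a longer halving time than dusk's, 27.8 h: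

green: F = 68.8 %, Z = 0.00375 M

The charge grows 3.00-fold from amber to green while my reckoned fraction made goes down from 39.0 % to 31.2 %, so I expect green's Z to be more than amber's and the row to rise.

The forecast gives 0.00157 M, 0.00226 M, 0.0029 M and 0.004 M, and says rises all the way, “with no sign of a turnover”. At amber it matches my figure, and at green it stands above mine.

The flasks give 0.00140 M, 0.00198 M, 0.00250 M and 0.00342 M: rises all the way.

    X ⇌ Q (K = 1.56, k = 1.11 × 10⁻⁴ /s)
    Q ⇌ E (K = 0.190, k = 4.64 × 10⁻⁵ /s)
    Q ⇌ G (K = 3.10, k = 4.77 × 10⁻⁵ /s)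
    E → Z (k = 8.94 × 10⁻⁴ /s)
    X ⇌ D (K = 0.226, k = 4.66 × 10⁻⁵ /s)
    2 X → L (k = 0.00378 /M/s)

Amber's Z of 35.0 % at 15.0 h gives a halving time of 24.1 h, longer than dusk's 21.0 h, and green's 28.5 % gives 31.0 h, longer than summer's 27.8 h. In amber at 15.0 h, the slowest mode of the whole flask has a half-life of 33.0 h, longer than both the run itself and the 24.1 h that amber's Z shows.

All runs come from a simulation from invented constants, noise included.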